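**Retrosynthetic overview**
- The acid is traced back through ester hydrolysis and an E-selective Horner–Wadsworth–Emmons olefination at C9'=C10' of the side chain to a 9-oxononyl dioxolane ester and a C7 dienylphosphonate.
- The dioxolane (ring atoms O1, O2, C3, C4, C5; C3 bears the acetate arm, C5 the chain) is cut at C4–C5 and O2–C3. One (3+2) annulation joins a bicyclic ozonide made from cyclodecanone with a chiral α-silyl-β,γ-unsaturated ester (an allylsilane).
- Enabling feature: O2–O1–C5, with C5 fully substituted, is a masked carbonyl oxide, and C4H2–C3, with C3 fully substituted, is a 1,1-disubstituted alkene. Chain carbon C9', eight methylenes from C5, is at the aldehyde level and can carry that carbonyl oxide as a 1,2,4-trioxolane.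
- Ring order: the temporary trioxolane is made first (step 3). The dioxolane closes in step 6 while the trioxolane opens and still ties the chain to the attacking peroxide oxygen, which fixes C5 relative to C3. The silyl group fixes C3 and is removed in step 7.

Key step: step 6

Assumption: methyl 3-methylbut-3-enoate is treated as purchasable (otherwise one esterification from commercial 3-methylbut-3-enoic acid), and Rh2(DOSP)4 is defined as the enantiomer that gives the (2S)-silane; if the conformational model for C3 induces the opposite sense, the other enantiomer is used instead.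

**Route**

Step 1
Reactants: 1 cyclodecanone
Product: 2 1-methylcyclodecan-1-ol
Conditions: MeMgBr (1.3 equiv), THF, 0 °C to rt; aq NH4Cl
Reagents that add atoms: methylmagnesium bromide, C[Mg]Br
Why: Grignard 1,2-addition to an unhindered ketone; no stereocenter is formed.

Step 2
Reactants: 2 1-methylcyclodecan-1-ol
Product: 3 1-methylcyclodec-1-ene (mixture of ring-alkene geometries)
Conditions: TsOH·H2O (5 mol %), toluene, reflux, Dean–Stark
Reagents that add atoms: none
Why: Acid-catalysed E1 dehydration under equilibrating conditions should favour the endocyclic trisubstituted alkene, and both ring geometries are equally useful because they converge on one ozonide.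

Step 3
Reactants: 3 1-methylcyclodec-1-ene
Product: 6 1-methyl-11,12,13-trioxabicyclo[8.2.1]tridecane (racemic), via primary ozonide 4 (not isolated), via tethered carbonyl oxide 5 (not isolated)
Conditions: O3/O2, pentane (high dilution), −78 °C; N2 purge; chromatography on silica
Reagents that add atoms: ozone, [O-][O+]=O
Why: Ozonolysis by the Criegee mechanism in a non-participating solvent, where the ketone O-oxide and the aldehyde formed on the same chain recombine to the secondary ozonide; its stereocenters are erased in step 6.

Step 4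
Reactants: 7 methyl 3-methylbut-3-enoate
Product: 8 methyl 2-diazo-3-methylbut-3-enoate
Conditions: p-ABSA (1.2 equiv), DBU (1.3 equiv), MeCN, 0 °C, dark; used at once
Reagents that add atoms: 4-acetamidobenzenesulfonyl azide, CC(=O)Nc1ccc(cc1)S(=O)(=O)N=[N+]=[N-]
Why: Regitz diazo transfer to the allylic α-methylene of a β,γ-unsaturated ester, the standard entry to vinyl diazoacetates.

Step 5
Reactants: 8 methyl 2-diazo-3-methylbut-3-enoate
Product: 9 methyl (2S)-2-[dimethyl(phenyl)silyl]-3-methylbut-3-enoate
Conditions: PhMe2SiH (2 equiv), Rh2(DOSP)4 (1 mol %, enantiomer chosen for the 2S product), pentane, −78 °C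
Reagents that add atoms: dimethylphenylsilane, C[SiH](C)c1ccccc1
Why: Rhodium-carbenoid Si–H insertion of a vinyl diazoacetate, in which the chiral dirhodium prolinate differentiates the carbenoid faces and sets the silicon-bearing stereocenter.

Step 6
Reactants: 6 1-methyl-11,12,13-trioxabicyclo[8.2.1]tridecane; 9 methyl (2S)-2-[dimethyl(phenyl)silyl]-3-methylbut-3-enoate
Product: 12 methyl (2S)-2-[dimethyl(phenyl)silyl]-2-[(3R,5S)-3,5-dimethyl-5-(9-oxononyl)-1,2-dioxolan-3-yl]acetate, via ring-opened peroxycarbenium stannate 10 (not isolated), via β-silyl carbenium ion 11 (not isolated)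
Conditions: 6 (1.5 equiv), SnCl4 (1.5 equiv), CH2Cl2, −78 °C; slow addition of 9 (1.0 equiv); aq NaHCO3 at −78 °C
Reagents that add atoms: none
Why: Proposed new method: SnCl4 binds the bridging ether oxygen of 6 and heterolysis of its tertiary C–O bond gives peroxycarbenium ion 10, whose distal peroxide oxygen stays tied to the chain end through the CH(OSnCl4) carbon (12-membered ring); the CH2 terminus of allylsilane 9 attacks the carbenium carbon (C4–C5 bond), the tertiary β-silyl carbenium ion 11 is captured by the distal peroxide oxygen (O2–C3 bond), and the oxonium so formed expels the tether carbon as the aldehyde. The closest known reaction type is the SnCl4-mediated (3+2) annulation of peroxycarbenium ions, generated from silylperoxy ketals or from simple ozonides, with alkenes and allyltrimethylsilane, together with the anti-selective (3+2) annulations of chiral ester-bearing allylsilanes with oxocarbenium ions; new here are the intramolecular tether and the α-silyl ester as chiral two-carbon partner. The dioxolane is closed by a 5-membered cation–oxygen collapse (5-exo with respect to the hyperconjugating C–Si bond), and the trioxolane is opened in the same event, so no ring other than the dioxolane remains. C3 is controlled by the silicon-bearing stereocenter: the peroxide unit adds to the alkene face anti to the C–Si bond in the conformer that keeps the allylic hydrogen beside the 2-methyl group (least A(1,2) strain), which should translate (2S) in 9 into (3R). C5 is controlled by the temporary ring: the stannyloxy-bearing carbon on the attacking oxygen has to sit on the face of the C5 chain to which it is still bonded and turns away from the bulky silyl ester arm on the neighbouring C3, so that chain and ester arm should end up trans (5S), a mismatched cation being expected to lose silicon instead of closing. The step needs annulation to win over desilylative allylation and over allylation of the released aldehyde, which the intramolecular capture by oxygen, the phenyldimethylsilyl group, −78 °C and the use of 9 as the limiting partner are meant to secure.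

Step 7
Reactants: 12 methyl (2S)-2-[dimethyl(phenyl)silyl]-2-[(3R,5S)-3,5-dimethyl-5-(9-oxononyl)-1,2-dioxolan-3-yl]acetate
Product: 13 methyl 2-[(3R,5S)-3,5-dimethyl-5-(9-oxononyl)-1,2-dioxolan-3-yl]acetate
Conditions: Bu4NF (1.2 equiv), AcOH (2 equiv), THF, 0 °C
Reagents that add atoms: none
Why: Fluoride-induced protodesilylation of an α-silyl ester, buffered so that the carbon is protonated as the C–Si bond breaks and no enolate lives long enough to open the ring by β-elimination of the peroxide; C3 and C5 are quaternary and untouched.

Step 8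
Reactants: 14 (2E,4E)-hepta-2,4-dienal
Product: 15 (2E,4E)-hepta-2,4-dien-1-ol
Conditions: NaBH4, MeOH, 0 °C
Reagents that add atoms: none
Why: Borohydride 1,2-reduction of a conjugated aldehyde, which leaves the diene geometry intact.

Step 9
Reactants: 15 (2E,4E)-hepta-2,4-dien-1-ol
Product: 16 (2E,4E)-1-bromohepta-2,4-diene
Conditions: PBr3 (0.4 equiv), Et2O, −10 °C, dark; used crude
Reagents that add atoms: phosphorus tribromide, BrP(Br)Br
Why: Bromination of a primary dienylic alcohol through its phosphite ester, with the conjugated primary bromide as the thermodynamically preferred allylic isomer.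

Step 10
Reactants: 16 (2E,4E)-1-bromohepta-2,4-diene
Product: 17 diethyl [(2E,4E)-hepta-2,4-dien-1-yl]phosphonate
Conditions: P(OEt)3 (1.5 equiv), neat, 110 °C
Reagents that add atoms: triethyl phosphite, CCOP(OCC)OCC
Why: Michaelis–Arbuzov reaction of a reactive primary allylic bromide, with bromoethane distilling out.

Step 11
Reactants: 13 methyl 2-[(3R,5S)-3,5-dimethyl-5-(9-oxononyl)-1,2-dioxolan-3-yl]acetate; 17 diethyl [(2E,4E)-hepta-2,4-dien-1-yl]phosphonate
Product: 19 methyl 2-[(3R,5S)-5-[(9E,11E,13E)-hexadeca-9,11,13-trien-1-yl]-3,5-dimethyl-1,2-dioxolan-3-yl]acetate, via lithiated phosphonate 18 (not isolated)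
Conditions: 17 (1.3 equiv), LiN(SiMe3)2 (1.25 equiv), THF, −78 °C; then 13, DMPU, −78 to 0 °C
Reagents that add atoms: none
Why: Horner–Wadsworth–Emmons olefination of an aliphatic aldehyde with an allylic phosphonate anion, which should give the E alkene through the equilibrated oxaphosphetane; the anion is pre-formed without excess base so that the ester is not enolised.

Step 12
Reactants: 19 methyl 2-[(3R,5S)-5-[(9E,11E,13E)-hexadeca-9,11,13-trien-1-yl]-3,5-dimethyl-1,2-dioxolan-3-yl]acetate
Product: 20 2-[(3R,5S)-5-[(9E,11E,13E)-hexadeca-9,11,13-trien-1-yl]-3,5-dimethyl-1,2-dioxolan-3-yl]acetic acid (CNP0181055.2)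
Conditions: LiOH·H2O (3 equiv), THF/MeOH/H2O, 0 °C to rt; 1 M HCl to pH 3–4 at 0 °C
Reagents that add atoms: lithium hydroxide, [Li+].[OH-]
Why: Saponification at the acyl carbon, which the dialkyl peroxide and the triene should tolerate; both stereocenters are quaternary and cannot epimerise by enolisation.

**Compound list**
1 | cyclodecanone | O=C1CCCCCCCCC1 | starting material
2 | 1-methylcyclodecan-1-ol | CC1(O)CCCCCCCCC1 | intermediate
3 | 1-methylcyclodec-1-ene (ring-alkene geometry mixture) | CC1=CCCCCCCCC1 | intermediate
4 | primary ozonide, 1-methyl-11,12,13-trioxabicyclo[8.3.0]tridecane | CC12CCCCCCCCC1OOO2 | intermediate (not isolated)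
5 | tethered carbonyl oxide, 10-oxoundecanal 10-O-oxide | CC(CCCCCCCCC=O)=[O+][O-] | intermediate (not isolated)
6 | 1-methyl-11,12,13-trioxabicyclo[8.2.1]tridecane (racemic) | CC12CCCCCCCCC(OO1)O2 | intermediate
7 | methyl 3-methylbut-3-enoate | COC(=O)CC(C)=C | starting material
8 | methyl 2-diazo-3-methylbut-3-enoate | COC(=O)C(=[N+]=[N-])C(C)=C | intermediate
9 | methyl (2S)-2-[dimethyl(phenyl)silyl]-3-methylbut-3-enoate | COC(=O)[C@@H]([Si](C)(C)c1ccccc1)C(C)=C | intermediate
10 | ring-opened peroxycarbenium stannate | CC1=[O+]OC(CCCCCCCC1)O[Sn-](Cl)(Cl)(Cl)Cl | intermediate (not isolated)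
11 | β-silyl carbenium ion | COC(=O)[C@@H]([Si](C)(C)c1ccccc1)[C+](C)C[C@]2(C)CCCCCCCCC(O[Sn-](Cl)(Cl)(Cl)Cl)OO2 | intermediate (not isolated)
12 | methyl (2S)-2-[dimethyl(phenyl)silyl]-2-[(3R,5S)-3,5-dimethyl-5-(9-oxononyl)-1,2-dioxolan-3-yl]acetate | O=CCCCCCCCC[C@@]1(C)C[C@](C)([C@H]([Si](C)(C)c2ccccc2)C(=O)OC)OO1 | intermediate
13 | methyl 2-[(3R,5S)-3,5-dimethyl-5-(9-oxononyl)-1,2-dioxolan-3-yl]acetate | O=CCCCCCCCC[C@@]1(C)C[C@](C)(CC(=O)OC)OO1 | intermediate
14 | (2E,4E)-hepta-2,4-dienal | CC/C=C/C=C/C=O | starting material
15 | (2E,4E)-hepta-2,4-dien-1-ol | CC/C=C/C=C/CO | intermediate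
16 | (2E,4E)-1-bromohepta-2,4-diene | CC/C=C/C=C/CBr | intermediate
17 | diethyl [(2E,4E)-hepta-2,4-dien-1-yl]phosphonate | CC/C=C/C=C/CP(=O)(OCC)OCC | intermediate
18 | lithiated phosphonate | CC/C=C/C=C/[CH-]P(=O)(OCC)OCC.[Li+] | intermediate (not isolated)
19 | methyl 2-[(3R,5S)-5-[(9E,11E,13E)-hexadeca-9,11,13-trien-1-yl]-3,5-dimethyl-1,2-dioxolan-3-yl]acetate | CC/C=C/C=C/C=C/CCCCCCCC[C@@]1(C)C[C@](C)(CC(=O)OC)OO1 | intermediate
20 | 2-[(3R,5S)-5-[(9E,11E,13E)-hexadeca-9,11,13-trien-1-yl]-3,5-dimethyl-1,2-dioxolan-3-yl]acetic acid | CC/C=C/C=C/C=C/CCCCCCCC[C@@]1(C)C[C@](C)(CC(=O)O)OO1 | target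

**Step count and risks**

Total step count: 12. Longest linear sequence: 7 steps (steps 1, 2, 3, 6, 7, 11, 12).

Steps most likely to fail:

1. Step 6 (proposed new method). The β-silyl carbenium ion may lose silicon (desilylative allylation) faster than the peroxide oxygen captures it. The trioxolane may rearrange under the Lewis acid. The aldehyde–stannate tether may break before the C–O bond forms, so that C5 is set without control. Fallback with known chemistry, setting out from 3 and 7: ozonolysis of 3 in CH2Cl2/MeOH at −78 °C should trap the ketone O-oxide as 10-hydroperoxy-10-methoxyundecanal F1. Silylation with Et3SiOTf and 2,6-lutidine gives 10-methoxy-10-[(triethylsilyl)peroxy]undecanal F2. The established SnCl4-mediated annulation of such silylperoxy ketals with 1,1-disubstituted alkenes, here with 7 in CH2Cl2 at −78 °C, gives methyl 2-[3,5-dimethyl-5-(9-oxononyl)-1,2-dioxolan-3-yl]acetate as a stereoisomer mixture F3. The trans racemate is separated on silica and its enantiomers by preparative HPLC on a chiral stationary phase, which returns to the route at 13; steps 4, 5 and 7 then fall away.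

2. Step 5. The vinyl diazo ester 8 may electrocyclise to a pyrazole before the carbenoid forms, or the insertion may be insufficiently enantioselective. Fallback, setting out from 7: deprotonation with LiN(iPr)2 in THF at −78 °C and C-silylation of the lithium dienolate at its α-carbon with PhMe2SiCl gives racemic methyl 2-[dimethyl(phenyl)silyl]-3-methylbut-3-enoate F4, any O-silyl ketene acetal reverting to 7 on aqueous work-up. Preparative HPLC on a chiral stationary phase separates the enantiomers and returns to the route at 9.

3. Step 11. The new double bond may form with incomplete E selectivity, or the aldehyde may be consumed by enolisation and aldol reaction under the basic phosphonate anion. Fallback with reversed polarity, setting out from 13 and the starting dienal 14: NaBH4 in MeOH reduces 13 to methyl 2-[(3R,5S)-5-(9-hydroxynonyl)-3,5-dimethyl-1,2-dioxolan-3-yl]acetate F5. A Mitsunobu reaction with 1-phenyl-1H-tetrazole-5-thiol (PPh3, DIAD, THF) gives methyl 2-[(3R,5S)-3,5-dimethyl-5-{9-[(1-phenyl-1H-tetrazol-5-yl)sulfanyl]nonyl}-1,2-dioxolan-3-yl]acetate F6. Oxidation with (NH4)6Mo7O24·4H2O and H2O2 in EtOH gives methyl 2-[(3R,5S)-3,5-dimethyl-5-{9-[(1-phenyl-1H-tetrazol-5-yl)sulfonyl]nonyl}-1,2-dioxolan-3-yl]acetate F7. Julia–Kocienski olefination of F7 with 14 (KN(SiMe3)2, DME, −60 °C) should give the E,E,E-triene and returns to the route at 19; steps 8 to 10 then fall away.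

Further compounds
F1 | step 6 | 10-hydroperoxy-10-methoxyundecanal | COC(C)(OO)CCCCCCCCC=O
F2 | step 6 | 10-methoxy-10-[(triethylsilyl)peroxy]undecanal | COC(C)(OO[Si](CC)(CC)CC)CCCCCCCCC=O
F3 | step 6 | methyl 2-[3,5-dimethyl-5-(9-oxononyl)-1,2-dioxolan-3-yl]acetate (stereoisomer mixture) | COC(=O)CC1(C)CC(C)(CCCCCCCCC=O)OO1
F4 | step 5 | methyl 2-[dimethyl(phenyl)silyl]-3-methylbut-3-enoate (racemic) | COC(=O)C([Si](C)(C)c1ccccc1)C(C)=C
F5 | step 11 | methyl 2-[(3R,5S)-5-(9-hydroxynonyl)-3,5-dimethyl-1,2-dioxolan-3-yl]acetate | OCCCCCCCCC[C@@]1(C)C[C@](C)(CC(=O)OC)OO1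
F6 | step 11 | methyl 2-[(3R,5S)-3,5-dimethyl-5-{9-[(1-phenyl-1H-tetrazol-5-yl)sulfanyl]nonyl}-1,2-dioxolan-3-yl]acetate | c1ccccc1-n1nnnc1SCCCCCCCCC[C@@]1(C)C[C@](C)(CC(=O)OC)OO1
F7 | step 11 | methyl 2-[(3R,5S)-3,5-dimethyl-5-{9-[(1-phenyl-1H-tetrazol-5-yl)sulfonyl]nonyl}-1,2-dioxolan-3-yl]acetate | O=S(=O)(CCCCCCCCC[C@@]1(C)C[C@](C)(CC(=O)OC)OO1)c1nnnn1-c1ccccc1
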